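**Plan** (flavanone numbering: ring A is the fully substituted benzene, ring B the 2,6‑dioxygenated phenyl, O2' the bridging oxygen; prenyl = 3‑methylbut‑2‑en‑1‑yl)
1. The target is the closed hemiketal of a (2R)‑flavanone. Cutting O2'–C4 (ring–chain) and O1–C2 (retro‑oxa‑Michael) gives a 2'‑hydroxychalcone, which is the water adduct of a 2‑arylchromenylium ion whose pyrylium ring sits on ring B.
2. Enabling feature: the ring O2'–C4–C3–C2–C1'–C2' fused to ring B is a latent 4‑pyranone. With C2 as a ketone, C3–H is acidic and the carbonyl, ortho to C2', activates a fluoride there. The chromone is cut at C3–C4 (Claisen) and O2'–C2' (SNAr) into ring A acid 9 and fluoro ketone 11.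
3. Ring A: carboxyl by ortho‑lithiation/CO2; pyran by prenal annulation of a symmetric 2‑prenylresorcinol (one regioisomer possible); prenyl by ortho‑lithiation of bis‑MOM 5‑methoxyresorcinol.
4. Forward: chromene ring, then (key step) the pyranone on ring B, then the chromenylium ion; water opens it, the ring A phenol closes ring C and a ring B phenol closes the ketal.
5. Stereochemistry: C2 (R) comes from a catalyst‑controlled oxa‑Michael addition in the last step; C4 follows from C2 because the bicyclo[3.3.1] bridge allows one relative configuration only.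

Key step: step 8

Assumption: the target is treated as the stable ring tautomer (cyclic hemiketal) of flavanone 20; the catalyst of step 10 is the pseudoenantiomer that gives 2R, and a model cyclization would be used to check the sense.

**Step 1**
Reactants: 1 5‑methoxyresorcinol
Product: 2 1‑methoxy‑3,5‑bis(methoxymethoxy)benzene
Conditions: NaH (2.4 equiv), MOMCl (2.4 equiv), DMF, 0 °C → rt
Reagents that add atoms: chloromethyl methyl ether (MOMCl), COCCl
Why: Williamson O‑alkylation of both phenoxides installs two chelating directing groups that survive organolithium chemistry.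

**Step 2**
Reactants: 2 1‑methoxy‑3,5‑bis(methoxymethoxy)benzene
Product: 4 5‑methoxy‑1,3‑bis(methoxymethoxy)‑2‑prenylbenzene, via aryllithium 3 (not isolated)
Conditions: n‑BuLi (1.1 equiv), THF, 0 °C → rt; CuI (10 mol%), prenyl bromide, −78 °C → rt
Reagents that add atoms: 1‑bromo‑3‑methylbut‑2‑ene (prenyl bromide), CC(C)=CCBr; n‑butyllithium, [Li]CCCC (lithium of 3 only)
Why: Directed ortho‑metalation should occur at the one position flanked by two chelating MOM‑oxy groups, and the aryllithium is allylated at the primary carbon of prenyl bromide under copper catalysis (SN2 allylation).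

**Step 3**
Reactants: 4 5‑methoxy‑1,3‑bis(methoxymethoxy)‑2‑prenylbenzene
Product: 5 5‑methoxy‑2‑prenylbenzene‑1,3‑diol
Conditions: HCl (1.25 M in MeOH), rt
Reagents that add atoms: none
Why: Acid‑catalysed acetal exchange with methanol should cleave both aryl MOM ethers under conditions mild enough to spare the trisubstituted prenyl alkene.

**Step 4**
Reactants: 5 5‑methoxy‑2‑prenylbenzene‑1,3‑diol
Product: 6 5‑methoxy‑2,2‑dimethyl‑8‑prenyl‑2H‑chromen‑7‑ol
Conditions: 3‑methylbut‑2‑enal (1.0 equiv, slow addition), ethylenediammonium diacetate (10 mol%), toluene, reflux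
Reagents that add atoms: 3‑methylbut‑2‑enal (prenal), CC(C)=CC=O
Why: Knoevenagel‑type C‑alkylation ortho to a free hydroxyl, dehydration to an ortho‑quinone methide and oxa‑6π electrocyclization give the 2,2‑dimethylchromene; the two open ring positions of 5 are equivalent by symmetry and each has only one neighbouring hydroxyl, so a single regioisomer is possible and one equivalent of enal limits double annulation.

**Step 5**
Reactants: 6 5‑methoxy‑2,2‑dimethyl‑8‑prenyl‑2H‑chromen‑7‑ol
Product: 7 5‑methoxy‑7‑(methoxymethoxy)‑2,2‑dimethyl‑8‑prenyl‑2H‑chromene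
Conditions: NaH (1.2 equiv), MOMCl (1.2 equiv), DMF, 0 °C → rt
Reagents that add atoms: chloromethyl methyl ether (MOMCl), COCCl
Why: Williamson O‑alkylation of the remaining phenoxide gives a MOM ether that protects the future O1 and directs the next lithiation.

**Step 6**
Reactants: 7 5‑methoxy‑7‑(methoxymethoxy)‑2,2‑dimethyl‑8‑prenyl‑2H‑chromene
Product: 9 5‑methoxy‑7‑(methoxymethoxy)‑2,2‑dimethyl‑8‑prenyl‑2H‑chromene‑6‑carboxylic acid, via aryllithium 8 (not isolated)
Conditions: n‑BuLi (1.2 equiv), TMEDA, THF, −78 → −20 °C; CO2, −78 °C → rt; cold dilute HCl to pH 3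
Reagents that add atoms: carbon dioxide, O=C=O; n‑butyllithium, [Li]CCCC (lithium of 8 only)
Why: Directed ortho‑metalation at the single remaining ring C–H, flanked by OMe and OMOM, then carboxylation of the aryllithium with CO2 should give the acid with unambiguous regiochemistry.

**Step 7**
Reactants: 10 1‑(2‑fluoro‑6‑hydroxyphenyl)ethan‑1‑one
Product: 11 1‑[2‑fluoro‑6‑(methoxymethoxy)phenyl]ethan‑1‑one
Conditions: MOMCl (1.3 equiv), K2CO3 (2 equiv), acetone, 0 °C → rt
Reagents that add atoms: chloromethyl methyl ether (MOMCl), COCCl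
Why: Williamson O‑alkylation of the phenoxide protects the ring B hydroxyl without touching the aryl fluoride or the methyl ketone.

**Step 8**
Reactants: 9 5‑methoxy‑7‑(methoxymethoxy)‑2,2‑dimethyl‑8‑prenyl‑2H‑chromene‑6‑carboxylic acid; 11 1‑[2‑fluoro‑6‑(methoxymethoxy)phenyl]ethan‑1‑one
Product: 15 5‑(methoxymethoxy)‑2‑[5‑methoxy‑7‑(methoxymethoxy)‑2,2‑dimethyl‑8‑prenyl‑2H‑chromen‑6‑yl]‑4H‑chromen‑4‑one, via acyl imidazole 12 (not isolated), via lithium enolate 13 (not isolated), via lithium diketonate 14 (not isolated)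
Conditions: 9, 1,1'‑carbonyldiimidazole (1.1 equiv), THF, rt; added to 11 (1.1 equiv) + LiN(SiMe3)2 (3.3 equiv), THF, −78 °C → rt; then DMF, 80 °C; AcOH quench
Reagents that add atoms: 1,1'‑carbonyldiimidazole, O=C(n1ccnc1)n1ccnc1 (imidazolyl group of 12 only); lithium bis(trimethylsilyl)amide, [Li]N([Si](C)(C)C)[Si](C)(C)C (lithium of 13 and 14 only)
Why: The lithium enolate 13 attacks the acyl imidazole 12 at carbon (crossed Claisen condensation, C3–C4 bond) and the product is deprotonated to the chelated lithium diketonate 14; on heating in DMF its C4 enolate oxygen adds to the fluorine‑bearing C2' of ring B, which lies ortho to the C2 carbonyl, and fluoride leaves from the Meisenheimer intermediate (intramolecular SNAr, O2'–C2' bond). The closest known reaction type is the base‑mediated cyclization of 1‑(2‑fluoroaryl)‑1,3‑diketones and related 2‑halobenzoyl β‑dicarbonyl compounds to chromones. The pyranone ring closes by a 6‑exo‑trig addition–elimination at the arene carbon; the other diketonate oxygen could only give a four‑membered ring. No stereocenter is formed. The step needs C‑ rather than O‑acylation, which the lithium counter‑ion in THF and the drain of any enol ester to the stable diketonate should secure, and displacement of fluoride rather than of the MOM‑oxy group at C6', which follows from the much greater activating effect and nucleofugality of fluorine in SNAr; because both ring A oxygens ortho to C4 are capped (OMe, OMOM), closure onto ring A is excluded.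

**Step 9**
Reactants: 15 5‑(methoxymethoxy)‑2‑[5‑methoxy‑7‑(methoxymethoxy)‑2,2‑dimethyl‑8‑prenyl‑2H‑chromen‑6‑yl]‑4H‑chromen‑4‑one
Product: 17 5‑hydroxy‑2‑(7‑hydroxy‑5‑methoxy‑2,2‑dimethyl‑8‑prenyl‑2H‑chromen‑6‑yl)chromenylium chloride, via chromen‑4‑ol 16 (not isolated)
Conditions: LiAlH4 (1.0 equiv), THF, 0 °C; aq. NaOH work‑up; crude 16, HCl (1.25 M in MeOH), 0 °C → rt; precipitation with Et2O
Reagents that add atoms: hydrogen chloride, Cl
Why: 1,2‑Hydride addition to the vinylogous ester carbonyl (as in a Stork–Danheiser reduction) should give the racemic 4H‑chromen‑4‑ol, which in acid loses water to the aromatic 2‑arylchromenylium ion while methanolic HCl removes both MOM groups by acetal exchange; no stereocenter remains after this step.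

**Step 10**
Reactants: 17 5‑hydroxy‑2‑(7‑hydroxy‑5‑methoxy‑2,2‑dimethyl‑8‑prenyl‑2H‑chromen‑6‑yl)chromenylium chloride
Product: 21 target hemiketal (2R,4R), via chromen‑2‑ol 18 (not isolated), via cis‑chalcone 19 (not isolated), via flavanone 20 (not isolated)
Conditions: N‑[3,5‑bis(trifluoromethyl)phenyl]‑N'‑(9‑deoxy‑epi‑quinin‑9‑yl or 9‑deoxy‑epi‑quinidin‑9‑yl)squaramide (10 mol%, whichever pseudoenantiomer leads to the 2R flavanone), NaHCO3 (1.2 equiv), H2O (5 equiv), toluene/CHCl3, −20 → 0 °C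
Reagents that add atoms: water, O
Why: Neutralization lets water add to C2 of the chromenylium ion, the hemiketal 18 opens to the cis‑chalcone 19, and the bifunctional cinchona squaramide (tertiary amine as general base for the ring A phenol, squaramide N–H bonds on the enone carbonyl) should direct the 6‑endo‑trig oxa‑Michael addition to one face of the β‑carbon and set C2 as R, after which a ring B hydroxyl adds to the C4 ketone to give the bridged hemiketal, whose C4 configuration is fixed by C2 through the bicyclo[3.3.1] bridge and whose formation removes the ketone needed for retro‑Michael racemization (asymmetric organocatalytic oxa‑Michael cyclization of a 2'‑hydroxychalcone followed by hemiketalization).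

**Compound list**
1 | 5‑methoxyresorcinol | COc1cc(O)cc(O)c1 | starting material
2 | 1‑methoxy‑3,5‑bis(methoxymethoxy)benzene | COCOc1cc(OC)cc(OCOC)c1 | intermediate
3 | [4‑methoxy‑2,6‑bis(methoxymethoxy)phenyl]lithium | [Li]c1c(OCOC)cc(OC)cc1OCOC | intermediate
4 | 5‑methoxy‑1,3‑bis(methoxymethoxy)‑2‑prenylbenzene | COCOc1cc(OC)cc(OCOC)c1CC=C(C)C | intermediate
5 | 5‑methoxy‑2‑prenylbenzene‑1,3‑diol | COc1cc(O)c(CC=C(C)C)c(O)c1 | intermediate
6 | 5‑methoxy‑2,2‑dimethyl‑8‑prenyl‑2H‑chromen‑7‑ol | COc1cc(O)c(CC=C(C)C)c2OC(C)(C)C=Cc12 | intermediate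
7 | 5‑methoxy‑7‑(methoxymethoxy)‑2,2‑dimethyl‑8‑prenyl‑2H‑chromene | COCOc1cc(OC)c2C=CC(C)(C)Oc2c1CC=C(C)C | intermediate
8 | 6‑lithio derivative of 7 | [Li]c1c(OC)c2C=CC(C)(C)Oc2c(CC=C(C)C)c1OCOC | intermediate
9 | 5‑methoxy‑7‑(methoxymethoxy)‑2,2‑dimethyl‑8‑prenyl‑2H‑chromene‑6‑carboxylic acid | COCOc1c(C(=O)O)c(OC)c2C=CC(C)(C)Oc2c1CC=C(C)C | intermediate
10 | 1‑(2‑fluoro‑6‑hydroxyphenyl)ethan‑1‑one | CC(=O)c1c(O)cccc1F | starting material
11 | 1‑[2‑fluoro‑6‑(methoxymethoxy)phenyl]ethan‑1‑one | COCOc1cccc(F)c1C(C)=O | intermediate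
12 | acyl imidazole of acid 9 | COCOc1c(C(=O)n2ccnc2)c(OC)c2C=CC(C)(C)Oc2c1CC=C(C)C | intermediate
13 | lithium enolate of ketone 11 | C=C(O[Li])c1c(F)cccc1OCOC | intermediate
14 | lithium enolate of 1‑[2‑fluoro‑6‑(methoxymethoxy)phenyl]‑3‑[5‑methoxy‑7‑(methoxymethoxy)‑2,2‑dimethyl‑8‑prenyl‑2H‑chromen‑6‑yl]propane‑1,3‑dione | [Li]OC(=CC(=O)c1c(F)cccc1OCOC)c1c(OC)c2C=CC(C)(C)Oc2c(CC=C(C)C)c1OCOC | intermediate
15 | 5‑(methoxymethoxy)‑2‑[5‑methoxy‑7‑(methoxymethoxy)‑2,2‑dimethyl‑8‑prenyl‑2H‑chromen‑6‑yl]‑4H‑chromen‑4‑one | COCOc1cccc2oc(-c3c(OC)c4C=CC(C)(C)Oc4c(CC=C(C)C)c3OCOC)cc(=O)c12 | intermediate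
16 | racemic 4H‑chromen‑4‑ol from 15 | COCOc1cccc2OC(c3c(OC)c4C=CC(C)(C)Oc4c(CC=C(C)C)c3OCOC)=CC(O)c12 | intermediate
17 | 5‑hydroxy‑2‑(7‑hydroxy‑5‑methoxy‑2,2‑dimethyl‑8‑prenyl‑2H‑chromen‑6‑yl)chromenylium chloride | Oc1cccc2[o+]c(-c3c(OC)c4C=CC(C)(C)Oc4c(CC=C(C)C)c3O)ccc12.[Cl-] | intermediate
18 | racemic 2‑(7‑hydroxy‑5‑methoxy‑2,2‑dimethyl‑8‑prenyl‑2H‑chromen‑6‑yl)‑2H‑chromene‑2,5‑diol | OC1(c2c(OC)c3C=CC(C)(C)Oc3c(CC=C(C)C)c2O)C=Cc2c(O)cccc2O1 | intermediate
19 | (Z)‑3‑(2,6‑dihydroxyphenyl)‑1‑(7‑hydroxy‑5‑methoxy‑2,2‑dimethyl‑8‑prenyl‑2H‑chromen‑6‑yl)prop‑2‑en‑1‑one | COc1c(C(=O)/C=C\c2c(O)cccc2O)c(O)c(CC=C(C)C)c2OC(C)(C)C=Cc12 | intermediate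
20 | (8R)‑8‑(2,6‑dihydroxyphenyl)‑5‑methoxy‑2,2‑dimethyl‑10‑prenyl‑7,8‑dihydro‑2H,6H‑pyrano[3,2‑g]chromen‑6‑one (the 2R flavanone) | COc1c2C=CC(C)(C)Oc2c(CC=C(C)C)c2c1C(=O)C[C@H](c1c(O)cccc1O)O2 | intermediate
21 | bridged hemiketal of 20, O2' bonded to C4 (flavanone numbering 2R,4R) | COc1c2c(c(CC=C(C)C)c3c1[C@@]1(O)C[C@@H](O3)c3c(O)cccc3O1)OC(C)(C)C=C2 | target

**Step count:** 10 steps in total. Longest linear sequence: 9 steps (steps 1–6, 8, 9, 10).

**Steps most likely to fail**

Step 10. The uncatalysed cyclization of the ring A phenoxide may compete with the catalysed path, and some retro‑Michael opening may occur before the ketal closes, so facial selectivity may be poor. The fallback sets out from 17. The cascade is run without chiral catalyst in aqueous methanol buffered with NaOAc/AcOH. It should pass through 18, 19 and the racemic flavanone F2 to the racemic hemiketal F1. The enantiomers are then separated by preparative chromatography on an amylose tris(3,5‑dimethylphenylcarbamate) stationary phase, which comes back to the route at 21.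

Step 9. During the slow MOM cleavage the freed ortho‑prenyl phenol may add to the protonated prenyl double bond, and the chromenylium ion may leak through the chalcone to racemic product. The fallback sets out from 15. Both MOM ethers are cleaved first at the chromone stage, where no cation‑forming group is present (ZnBr2, n‑PrSH, CH2Cl2, 0 °C), to give 5‑hydroxy‑2‑(7‑hydroxy‑5‑methoxy‑2,2‑dimethyl‑8‑prenyl‑2H‑chromen‑6‑yl)‑4H‑chromen‑4‑one F3. The phenols are masked as the bis(trimethylsilyl) ether F4 (Me3SiCl, Et3N). Reduction with i‑Bu2AlH at −78 °C gives the silylated chromen‑4‑ol F5. A few minutes in cold dilute HCl/THF should remove the silyl groups and ionize the carbinol, which comes back to the route at 17.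

Step 8. The enolate may attack the doubly ortho‑substituted acyl imidazole too slowly, so that self‑condensation of the fluoro ketone enolate or O‑acylation takes over. The fallback sets out from 7. Aryllithium 8 is quenched with DMF to give 5‑methoxy‑7‑(methoxymethoxy)‑2,2‑dimethyl‑8‑prenyl‑2H‑chromene‑6‑carbaldehyde F6, a much less hindered electrophile. Aldol addition of lithium enolate 13 gives the β‑hydroxy ketone F7. Dess–Martin oxidation gives the neutral 1,3‑diketone F8. K2CO3 in DMF at 80 °C then closes the pyranone by SNAr, which comes back to the route at 15.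

**Further compounds**
F1 | step 10 | racemic bridged hemiketal (racemate of 21) | COc1c2c(c(CC=C(C)C)c3c1C1(O)CC(O3)c3c(O)cccc3O1)OC(C)(C)C=C2
F2 | step 10 | racemic flavanone (racemate of 20) | COc1c2C=CC(C)(C)Oc2c(CC=C(C)C)c2c1C(=O)CC(c1c(O)cccc1O)O2
F3 | step 9 | 5‑hydroxy‑2‑(7‑hydroxy‑5‑methoxy‑2,2‑dimethyl‑8‑prenyl‑2H‑chromen‑6‑yl)‑4H‑chromen‑4‑one | Oc1cccc2oc(-c3c(OC)c4C=CC(C)(C)Oc4c(CC=C(C)C)c3O)cc(=O)c12
F4 | step 9 | bis(trimethylsilyl) ether of F3 | C[Si](C)(C)Oc1cccc2oc(-c3c(OC)c4C=CC(C)(C)Oc4c(CC=C(C)C)c3O[Si](C)(C)C)cc(=O)c12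
F5 | step 9 | racemic 4H‑chromen‑4‑ol from F4 | C[Si](C)(C)Oc1cccc2OC(c3c(OC)c4C=CC(C)(C)Oc4c(CC=C(C)C)c3O[Si](C)(C)C)=CC(O)c12
F6 | step 8 | 5‑methoxy‑7‑(methoxymethoxy)‑2,2‑dimethyl‑8‑prenyl‑2H‑chromene‑6‑carbaldehyde | COCOc1c(C=O)c(OC)c2C=CC(C)(C)Oc2c1CC=C(C)C
F7 | step 8 | racemic 1‑[2‑fluoro‑6‑(methoxymethoxy)phenyl]‑3‑hydroxy‑3‑[5‑methoxy‑7‑(methoxymethoxy)‑2,2‑dimethyl‑8‑prenyl‑2H‑chromen‑6‑yl]propan‑1‑one | COCOc1c(C(O)CC(=O)c2c(F)cccc2OCOC)c(OC)c2C=CC(C)(C)Oc2c1CC=C(C)C
F8 | step 8 | 1‑[2‑fluoro‑6‑(methoxymethoxy)phenyl]‑3‑[5‑methoxy‑7‑(methoxymethoxy)‑2,2‑dimethyl‑8‑prenyl‑2H‑chromen‑6‑yl]propane‑1,3‑dione | COCOc1c(C(=O)CC(=O)c2c(F)cccc2OCOC)c(OC)c2C=CC(C)(C)Oc2c1CC=C(C)C
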